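The neighbour flask that holds 0.075 M of solid reagent in place of 0.300 M raises the same question as the flask itself: does the clock or the balance of step 1 set the amount of target?

starting material 0.30 M; second substrate 0.300 M; solid reagent 0.300 M; time 1.5 h

    starting material + coupling partner ⇌ target (K1 = 5.4 M⁻¹, k1 = 0.32 M⁻¹ s⁻¹)
    second substrate + coupling partner ⇌ second product (K2 = 0.23 M⁻¹, k2 = 0.21 M⁻¹ s⁻¹)
    solid reagent ⇌ coupling partner, rate k3*(cs3 - [coupling partner]) while solid is left; crystals form when [coupling partner] > cs3 (cs3 = 0.26 M, k3 = 0.0019 s⁻¹)

- share of the starting material used up at 1.5 h
- target at 1.5 h, in percent of the starting material charged

Turned round, the target would fall short of the balance on the whole charge if solid reagent still lay in the flask at 1.5 h. That requires either [coupling partner] reaching 0.26 M, where dissolution stops, or dissolution outlasting the run.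

To see how far the flask stands from this, take one end first. With [coupling partner] held at the charge of solid reagent, step 1 at equilibrium gives a yield of 61.8%, but each target takes up one coupling partner, so this end is too high. Step 2 is set aside because its pull, the equilibrium constant times the starting concentration of its substrate, is 0.069, much weaker than the 1.6 of step 1. Joining the equilibrium to the balance of partner then gives a quadratic whose smaller root, as a share of the starting material charged, is 46.5%. This is the equilibrium ceiling: the yield of target once the solid reagent has dissolved and step 1 has come to equilibrium, with step 2 set aside.

It leaves [coupling partner] at 0.161 M, below the solubility. With [coupling partner] held at that concentration throughout, the charge of solid reagent takes an estimated 26.5 min to dissolve, which is shorter than the run. The half-life of coupling partner by the forward rate of step 1 alone, at the concentrations as charged, is 0.12 min, much shorter than that estimate. On this reckoning the flask stands inside thermodynamic control, and the reckoning commits to the ceiling.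

The forecast gives 45.4% for conversion and 45.4% for yield, each within 44% to 47%, “limited by the equilibrium rather than by kinetics”. Its yield lies 1.1 percentage points below the ceiling.

The flask gives 45.4% conversion and 45.4% yield, 1.1 points under the ceiling of 46.5%. In the flask, the half-life of coupling partner by the forward rate of step 1 alone is 0.22 min at the asked time, much shorter than the 0.0973 h by which half of the dissolution is done, and that time is much shorter than the run. For the neighbour flask, the same ceiling is 14.5%, and its yield of target stands at 14.1%.

(The rate constants stand for no real mixture; no experiment stands behind them.)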